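## Analysis of the target

Target 21 is methyl 7-hydroxy-5-[2-(4-hydroxyphenyl)ethyl]-2,2-dimethyl-8-(3-methylbut-2-enyl)-2H-chromene-6-carboxylate: a fully substituted benzene ring (ring A) fused to a 2,2-dimethyl-2H-pyran (ring C) and linked by a two-carbon chain to a para-hydroxyphenyl ring (ring B). There is no stereocentre: the chromene double bond is cis by ring constraint and the prenyl double bond carries two identical methyl groups, so no configurational relationship has to be controlled. The sensitive functions are the 2H-chromene (an allylic, benzylic ether that opens or hydrates in strong acid), the prenyl group ortho to a phenol (acid closes it to a chroman) and the two phenols, and both alkenes exclude hydrogenolysis and halogen-type oxidants. The methyl ester sits between two ortho substituents and is hydrogen-bonded to the neighbouring hydroxyl, so it is hindered and awkward to introduce late. The difficulty is regiochemical: six different substituents in a fixed order around ring A, with two ring A oxygens that end up in different roles (one free, one in the pyran). The strategy reads ring A, numbered C1 (ester), C2 (hydroxyl), C3 (prenyl), C4 (pyran oxygen), C5 (pyran carbon) and C6 (arylethyl), as two pieces. C6–C1–C2–C3 with its four substituents is the diene of a 4-oxygenated 2-pyrone-5-carboxylate, and C4–C5 with its oxygen is an ynol ether.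

## Retrosynthetic reasoning

The last change is not skeletal: the two phenols of 21 are uncovered from the bis(methoxymethyl) ether 20. The acetal is chosen because it comes off under mild acid in the presence of both alkenes and the ester, survives fluoride, base, zerovalent palladium and heat, and leaves both oxygens in one operation.

Ring C of 20 is cut at the O–CMe2 bond and at the bond from ring A C5 to the vinylic carbon, leading to phenol 17 and enal 18. The cut is made here because the annulation needs only a free phenol with one open ortho position, and in 17 that position is unique: C3 carries the prenyl group, so only C5 can react. The forward step must join C5 to the aldehyde carbon, dehydrate to the ortho-quinone methide 19 and close the pyran by 6π electrocyclisation.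

For that step O4 alone should be free, so 17 is taken back to silyl ether 16. In 16, O4 carries a fluoride-labile silyl group while O2 and the ring B oxygen carry acetals. This difference is not made by selective protection; it comes from the two building blocks of the next disconnection.

Ring A of 16 is cut at C3–C4 and C5–C6. This gives a four-carbon unit (C6, C1, C2, C3) holding four of the six substituents and a two-carbon unit (C4, C5) holding the silyloxy group and the only ring hydrogen. With a carbonyl–oxygen bridge between C3 and C6 the four-carbon unit is pyrone 10 (pyrone C3, C4, C5, C6 = ring A C3, C2, C1, C6), and the two-carbon unit is siloxyacetylene 14. Cutting here, rather than substituting a resorcinol step by step, means three contiguous carbon substituents never have to be placed by aromatic substitution, and the hindered ester is present from the start. The forward reaction must be a (4+2) addition in which the CH of 14 bonds to pyrone C6 and the oxygen-bearing carbon to pyrone C3. Decarboxylative retro-(4+2) of the bridged lactone 15 then gives the arene without any oxidant.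

Pyrone 10 is the O4 acetal of hydroxypyrone 9. In 9 the bond from C3 to the prenyl group is cut, giving 7 and allylic acetate 8. C3 is the nucleophilic carbon of a 4-hydroxy-2-pyrone and the only unsubstituted one in 7, so a palladium-allyl electrophile should go there. Doing this on the ring rather than on the open chain avoids mixtures of mono- and dialkylated keto esters.

The lactone C–O bond of 7 is cut to the open-chain tricarbonyl diester 6. The bond from its central carbon to the side-chain carbonyl is then cut to keto diester 4 and acid chloride 5. Compound 4 supplies pyrone C2 to C5 with the ester in place, 5 supplies C6 with the arylethyl chain, and condensation alone reaches the pyrone oxidation level. Chloride 5 comes from acid 3, and 3 from phenolic acid 1 through the doubly alkylated intermediate 2.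

Siloxyacetylene 14 is cut at O–Si to ynolate 13 and at C–O to acetylide 12, which comes from acetylene 11. The oxygen is delivered to carbon by an electrophilic peroxide oxygen and then capped with a bulky silyl group.

## Alternatives that were turned down

Alternative 1: The pyran is cut at aryl–O, aryl–C and O–CMe2, so that the chromene 5-bromo-7-(methoxymethoxy)-2,2-dimethyl-2H-chromene A1 comes from an aryne and aldehyde 18.
- **Forward key step:** a fluoride source releases the aryne from 2-bromo-4-(methoxymethoxy)-6-(trimethylsilyl)phenyl trifluoromethanesulfonate A2. The carbonyl oxygen of 18 adds to the aryne carbon remote from bromine, the (2+2) adduct opens to an ortho-quinone methide, and 6π closure gives A1.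
- **For:** the step runs at ambient temperature, makes ring C in one operation with the oxygen placed by the inductive effect of bromine, and leaves a bromide as handle for the arylethyl chain.
- **Against:** A1 still lacks the ester, the prenyl group and the arylethyl chain. They would be added one at a time, by cross-coupling and two ortho-metalations, on an acid-sensitive chromene. The ester would have to enter last or nearly last, at the most crowded position, with uncertain site selectivity between the two carbons flanking the acetal oxygen. A2 is itself a tetrasubstituted benzene needing several steps.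
- **Comparison:** the key step of Alternative 1 is milder and better behaved than a thermally forced cycloaddition. The chosen strategy instead fixes all six substituents of ring A by construction, with no late aromatic C–H functionalisation.

Alternative 2: One carbon of ring C is removed, so that the chroman-3-one methyl 5-{2-[4-(tert-butyldimethylsilyloxy)phenyl]ethyl}-7-hydroxy-2,2-dimethyl-8-(3-methylbut-2-enyl)-3-oxochromane-6-carboxylate A3 comes from the ring-contracted benzofuranone methyl 4-{2-[4-(tert-butyldimethylsilyloxy)phenyl]ethyl}-6-hydroxy-2,2-dimethyl-7-(3-methylbut-2-enyl)-3-oxo-2,3-dihydro-1-benzofuran-5-carboxylate A4.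
- **Forward key step:** a silyl diazomethane activated by a boron Lewis acid adds to the ketone of A4 and the ring A carbon migrates as the diazo nitrogen leaves, inserting a CH2 group and giving A3. Reduction of the ketone of A3 and dehydration would then give the chromene.
- **For:** low temperature, and the pyran oxygen is in place beyond doubt.
- **Against:** the step makes one skeletal bond and presupposes the fully substituted ring A, which is the real problem of the target. In A4 the aryl carbon and the oxygen-bearing quaternary carbon compete as migrating groups. The diazoalkane can alkylate the free phenol, and the Lewis acid meets a prenyl group ortho to a phenol. Two further steps are needed to take A3 to the chromene.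
- **Comparison:** Alternative 2 is stronger only in the mildness of its key step. The chosen strategy solves ring A and reaches ring C by a single annulation on phenol 17.

Alternative 3: Ring A is cut at C1–C6 and C2–C3, so that methyl trans-2-hydroxy-6-{2-[4-(methoxymethoxy)phenyl]ethyl}-3-(3-methylbut-2-enyl)-4-oxocyclohex-2-ene-1-carboxylate A5 (racemic) comes from the enone (E)-1-[4-(methoxymethoxy)phenyl]-9-methyldeca-3,8-dien-5-one A6 and a malonate diester.
- **Forward key step:** Michael addition of the malonate to the β-carbon of A6, then Claisen closure of the prenyl-bearing ketone methylene onto a malonate ester, gives A5. Dehydrogenation would give the resorcylate methyl 2,4-dihydroxy-6-{2-[4-(methoxymethoxy)phenyl]ethyl}-3-(3-methylbut-2-enyl)benzoate A7, and A7 would then be taken on by chromene annulation and deprotection.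
- **For:** cheap, convergent and classical for resorcylates. All ring A carbons and all four carbon substituents are set in one operation from A6, with no hindered cycloaddition.
- **Against:** A5 is below the aromatic oxidation level. To reach A7 the cyclic β-dicarbonyl must be dehydrogenated beside an electron-rich trisubstituted alkene, and the usual halogen-based or quinone oxidants attack that alkene or cause cyclisation of the enol oxygen onto it.
- **Comparison:** on step count, cost and precedent Alternative 3 is as strong as or stronger than the chosen route. The chosen strategy instead reaches the aromatic level by decarboxylation with no oxidant, so the prenyl group is never exposed, and it keeps O2 masked while ring C is closed on O4.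

Key step: step 7

Remark on the chemistry: 21 has no stereocentre and only the transient bridged lactone 15 is chiral (formed as a racemate). Siloxyacetylene 14 is assumed not to be purchasable and is made in step 6, and the prenyl donor is the commercial acetate 8.

## Route

Step 1
Reactants: 1 3-(4-hydroxyphenyl)propanoic acid
Product: 3 3-[4-(methoxymethoxy)phenyl]propanoic acid, via bis-methoxymethyl intermediate 2 (not isolated)
Conditions: MOMCl, iPr2NEt, CH2Cl2, 0 °C to rt; then LiOH, THF/H2O, rt; cold 1 M HCl to pH 4
Reagents that add atoms: chloromethyl methyl ether, COCCl; lithium hydroxide, [Li+].[OH-]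
Why: Amine-mediated O-alkylation covers phenol and acid alike; hydroxide then cleaves only the acyl–oxygen bond of the methoxymethyl ester (saponification), because the aryl acetal is stable to base.

Step 2
Reactants: 3 3-[4-(methoxymethoxy)phenyl]propanoic acid; 4 dimethyl 3-oxopentanedioate
Product: 6 dimethyl 2-{3-[4-(methoxymethoxy)phenyl]propanoyl}-3-oxopentanedioate, via acid chloride 5 (not isolated)
Conditions: 1-chloro-N,N,2-trimethylprop-1-en-1-amine, CH2Cl2, 0 °C to rt; then 4, MgCl2, pyridine, MeCN, 0 °C to rt; cold dilute HCl
Reagents that add atoms: none
Why: The chloroenamine makes the acid chloride without free HCl, which protects the aryl acetal; the magnesium chelate of the β-keto diester is then C-acylated (soft-enolisation Claisen-type acylation), chelation suppressing O-acylation.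

Step 3
Reactants: 6 dimethyl 2-{3-[4-(methoxymethoxy)phenyl]propanoyl}-3-oxopentanedioate
Product: 7 methyl 4-hydroxy-6-{2-[4-(methoxymethoxy)phenyl]ethyl}-2-oxo-2H-pyran-5-carboxylate
Conditions: DBU, PhMe, 80 °C; then cold 1 M HCl
Reagents that add atoms: none
Why: The enol oxygen of the side-chain ketone attacks the remote ester and expels methanol (lactonisation of a 3,5-dioxo ester to a 4-hydroxy-2-pyrone); an amidine base in an aprotic solvent favours this O-cyclisation over the Dieckmann closure to a phloroglucinol.

Step 4
Reactants: 7 methyl 4-hydroxy-6-{2-[4-(methoxymethoxy)phenyl]ethyl}-2-oxo-2H-pyran-5-carboxylate; 8 3-methylbut-2-enyl acetate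
Product: 9 methyl 4-hydroxy-6-{2-[4-(methoxymethoxy)phenyl]ethyl}-3-(3-methylbut-2-enyl)-2-oxo-2H-pyran-5-carboxylate
Conditions: Pd(PPh3)4 (5 mol %), DBU, THF, 50 °C; then cold 1 M HCl
Reagents that add atoms: none
Why: Tsuji–Trost allylation: the soft pyronate attacks the unsubstituted terminus of the π-(1,1-dimethylallyl)palladium cation at C3, its only free nucleophilic carbon; any O-allyl isomer re-ionises under zerovalent palladium, so the C-prenyl product should accumulate.

Step 5
Reactants: 9 methyl 4-hydroxy-6-{2-[4-(methoxymethoxy)phenyl]ethyl}-3-(3-methylbut-2-enyl)-2-oxo-2H-pyran-5-carboxylate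
Product: 10 methyl 4-(methoxymethoxy)-6-{2-[4-(methoxymethoxy)phenyl]ethyl}-3-(3-methylbut-2-enyl)-2-oxo-2H-pyran-5-carboxylate
Conditions: MOMCl, iPr2NEt, CH2Cl2, 0 °C to rt
Reagents that add atoms: chloromethyl methyl ether, COCCl
Why: O-alkylation of the vinylogous acid; the hard chloromethyl ether should react at O4 of the pyronate to keep the 2-pyrone form, and the acidic proton that would destroy the ynol ether in step 7 is removed.

Step 6
Reactants: 11 acetylene
Product: 14 (triisopropylsilyloxy)acetylene, via lithium acetylide 12 (not isolated), via lithium ethynolate 13 (not isolated)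
Conditions: n-BuLi, THF, −78 °C; t-BuOOLi (from t-BuOOH and LiN(SiMe3)2), −78 to 0 °C; iPr3SiOTf, −78 °C
Reagents that add atoms: tert-butyl hydroperoxide, CC(C)(C)OO; triisopropylsilyl trifluoromethanesulfonate, CC(C)[Si](C(C)C)(C(C)C)OS(=O)(=O)C(F)(F)F
Why: Electrophilic oxygenation of a lithium acetylide by a lithium alkyl peroxide gives the ynolate, which the bulky silyl triflate should capture at oxygen; the isopropyl groups also slow the later shift of silicon from oxygen to carbon.

Step 7
Reactants: 10 methyl 4-(methoxymethoxy)-6-{2-[4-(methoxymethoxy)phenyl]ethyl}-3-(3-methylbut-2-enyl)-2-oxo-2H-pyran-5-carboxylate; 14 (triisopropylsilyloxy)acetylene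
Product: 16 methyl 2-(methoxymethoxy)-6-{2-[4-(methoxymethoxy)phenyl]ethyl}-3-(3-methylbut-2-enyl)-4-(triisopropylsilyloxy)benzoate, via oxabicyclo[2.2.2]octadienone adduct 15 (not isolated)
Conditions: 14 (3 equiv), PhMe, 120 °C, sealed tube
Reagents that add atoms: none
Why: This is an inverse-electron-demand Diels–Alder reaction in which the pyrone diene C3=C4–C5=C6, its LUMO lowered by the lactone carbonyl and the C5 ester, meets the high-lying HOMO of the ynol ether. Bonding should be asynchronous: the nucleophilic CH terminus of 14 attacks pyrone C6, which is the β-carbon of the C5 ester and carries the ring oxygen, and the siloxy carbon then closes onto C3 to give bridged lactone 15. Lactone 15 loses CO2 by retro-(4+2), which is irreversible and delivers the benzene ring at the aromatic oxidation level. The closest known reaction type is the decarboxylative cycloaddition of 2-pyrone-5-carboxylates with ynamines, alkoxyalkynes and ketene acetals. Ring A is closed by an intermolecular (4+2) cycloaddition that forms the ring A bonds C3–C4 and C5–C6, not by cyclisation of a chain. No stereocentre results, because the two bridgehead carbons of 15 become sp2 when the bridge leaves. The selectivity needed is regiochemical (siloxy carbon next to the prenyl-bearing carbon) and is secured by the polarity match just described; the prenyl alkene and ring B are poor partners for either component. The 4-alkoxy donor and the full substitution of the diene slow the addition, which is why heat and an excess of the very electron-rich alkyne are used, and the triisopropylsilyl group is chosen to keep silyl migration in 14 slow at that temperature.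

Step 8
Reactants: 16 methyl 2-(methoxymethoxy)-6-{2-[4-(methoxymethoxy)phenyl]ethyl}-3-(3-methylbut-2-enyl)-4-(triisopropylsilyloxy)benzoate
Product: 17 methyl 4-hydroxy-2-(methoxymethoxy)-6-{2-[4-(methoxymethoxy)phenyl]ethyl}-3-(3-methylbut-2-enyl)benzoate
Conditions: Bu4NF, AcOH, THF, 0 °C
Reagents that add atoms: none
Why: Fluoride-induced cleavage of the aryl silyl ether, driven by the Si–F bond; the acetals, the ester and both alkenes are inert, and the acetic acid buffer keeps the phenoxide from side reactions.

Step 9
Reactants: 17 methyl 4-hydroxy-2-(methoxymethoxy)-6-{2-[4-(methoxymethoxy)phenyl]ethyl}-3-(3-methylbut-2-enyl)benzoate; 18 3-methylbut-2-enal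
Product: 20 methyl 7-(methoxymethoxy)-5-{2-[4-(methoxymethoxy)phenyl]ethyl}-2,2-dimethyl-8-(3-methylbut-2-enyl)-2H-chromene-6-carboxylate, via ortho-quinone methide 19 (not isolated)
Conditions: H3NCH2CH2NH3(OAc)2 (20 mol %), xylene, 130 °C
Reagents that add atoms: none
Why: Ammonium-acetate-catalysed phenol–enal annulation: Knoevenagel-type C-alkylation at C5 (the only free ortho carbon, activated ortho by O4 and para by O2) through the iminium ion of 18, dehydration to 19, then oxa-6π electrocyclisation to the 2H-chromene.

Step 10
Reactants: 20 methyl 7-(methoxymethoxy)-5-{2-[4-(methoxymethoxy)phenyl]ethyl}-2,2-dimethyl-8-(3-methylbut-2-enyl)-2H-chromene-6-carboxylate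
Product: 21 methyl 7-hydroxy-5-[2-(4-hydroxyphenyl)ethyl]-2,2-dimethyl-8-(3-methylbut-2-enyl)-2H-chromene-6-carboxylate
Conditions: HCl (0.5 M), MeOH, rt to 40 °C
Reagents that add atoms: none
Why: Acid-catalysed acetal exchange with the solvent removes both methoxymethyl groups; the acid is kept dilute so that the freed O7–H should not add across the prenyl double bond, and methanol makes any ester exchange degenerate.

## Compound list

1 | 3-(4-hydroxyphenyl)propanoic acid | OC(=O)CCc1ccc(O)cc1 | starting material
2 | methoxymethyl 3-[4-(methoxymethoxy)phenyl]propanoate | COCOC(=O)CCc1ccc(OCOC)cc1 | intermediate (not isolated)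
3 | 3-[4-(methoxymethoxy)phenyl]propanoic acid | COCOc1ccc(CCC(=O)O)cc1 | intermediate
4 | dimethyl 3-oxopentanedioate | COC(=O)CC(=O)CC(=O)OC | starting material
5 | 3-[4-(methoxymethoxy)phenyl]propanoyl chloride | COCOc1ccc(CCC(=O)Cl)cc1 | intermediate (not isolated)
6 | dimethyl 2-{3-[4-(methoxymethoxy)phenyl]propanoyl}-3-oxopentanedioate | COC(=O)CC(=O)C(C(=O)OC)C(=O)CCc1ccc(OCOC)cc1 | intermediate
7 | methyl 4-hydroxy-6-{2-[4-(methoxymethoxy)phenyl]ethyl}-2-oxo-2H-pyran-5-carboxylate | COC(=O)C1=C(CCc2ccc(OCOC)cc2)OC(=O)C=C1O | intermediate
8 | 3-methylbut-2-enyl acetate | CC(=O)OCC=C(C)C | starting material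
9 | methyl 4-hydroxy-6-{2-[4-(methoxymethoxy)phenyl]ethyl}-3-(3-methylbut-2-enyl)-2-oxo-2H-pyran-5-carboxylate | COC(=O)C1=C(CCc2ccc(OCOC)cc2)OC(=O)C(CC=C(C)C)=C1O | intermediate
10 | methyl 4-(methoxymethoxy)-6-{2-[4-(methoxymethoxy)phenyl]ethyl}-3-(3-methylbut-2-enyl)-2-oxo-2H-pyran-5-carboxylate | COCOC1=C(CC=C(C)C)C(=O)OC(CCc2ccc(OCOC)cc2)=C1C(=O)OC | intermediate
11 | acetylene | C#C | starting material
12 | lithium acetylide | [Li+].[C-]#C | intermediate (not isolated)
13 | lithium ethynolate | [Li+].[O-]C#C | intermediate (not isolated)
14 | (triisopropylsilyloxy)acetylene | C#CO[Si](C(C)C)(C(C)C)C(C)C | intermediate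
15 | methyl 5-(methoxymethoxy)-1-{2-[4-(methoxymethoxy)phenyl]ethyl}-4-(3-methylbut-2-enyl)-3-oxo-8-(triisopropylsilyloxy)-2-oxabicyclo[2.2.2]octa-5,7-diene-6-carboxylate (racemic, one enantiomer drawn) | O=C1O[C@]2(CCc3ccc(OCOC)cc3)C=C(O[Si](C(C)C)(C(C)C)C(C)C)[C@@]1(CC=C(C)C)C(OCOC)=C2C(=O)OC | intermediate (not isolated)
16 | methyl 2-(methoxymethoxy)-6-{2-[4-(methoxymethoxy)phenyl]ethyl}-3-(3-methylbut-2-enyl)-4-(triisopropylsilyloxy)benzoate | COC(=O)c1c(OCOC)c(CC=C(C)C)c(O[Si](C(C)C)(C(C)C)C(C)C)cc1CCc1ccc(OCOC)cc1 | intermediate
17 | methyl 4-hydroxy-2-(methoxymethoxy)-6-{2-[4-(methoxymethoxy)phenyl]ethyl}-3-(3-methylbut-2-enyl)benzoate | COC(=O)c1c(OCOC)c(CC=C(C)C)c(O)cc1CCc1ccc(OCOC)cc1 | intermediate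
18 | 3-methylbut-2-enal | CC(C)=CC=O | starting material
19 | methyl 6-(methoxymethoxy)-2-{2-[4-(methoxymethoxy)phenyl]ethyl}-5-(3-methylbut-2-enyl)-3-(3-methylbut-2-enylidene)-4-oxocyclohexa-1,5-diene-1-carboxylate (exocyclic alkene geometry not defined) | COC(=O)C1=C(CCc2ccc(OCOC)cc2)C(=CC=C(C)C)C(=O)C(CC=C(C)C)=C1OCOC | intermediate (not isolated)
20 | methyl 7-(methoxymethoxy)-5-{2-[4-(methoxymethoxy)phenyl]ethyl}-2,2-dimethyl-8-(3-methylbut-2-enyl)-2H-chromene-6-carboxylate | COC(=O)c1c(OCOC)c(CC=C(C)C)c2c(c1CCc1ccc(OCOC)cc1)C=CC(C)(C)O2 | intermediate
21 | methyl 7-hydroxy-5-[2-(4-hydroxyphenyl)ethyl]-2,2-dimethyl-8-(3-methylbut-2-enyl)-2H-chromene-6-carboxylate | COC(=O)c1c(O)c(CC=C(C)C)c2c(c1CCc1ccc(O)cc1)C=CC(C)(C)O2 | target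

## Step count and least certain steps

Total step count: 10. Longest linear sequence: 9 steps (steps 1 to 5 and 7 to 10, from 1); step 6 is a one-step branch.

**Step 7 (key step).** The cycloaddition may not outrun the decay of 14. The 4-alkoxy group raises the LUMO of the diene and both reacting carbons of 10 are fully substituted. The temperature required may therefore be one at which the silyl group of 14 migrates from oxygen to carbon or the alkyne oligomerises. A stepwise (2+2) addition across C5–C6 is a second possible diversion.
Fallback: keep pyrone 10 but replace the alkyne by a ketene bis(silyl) acetal, a more nucleophilic alkene that cannot undergo the oxygen-to-carbon silyl shift. 1,1-Bis(trimethylsilyloxy)ethene F1, made from trimethylsilyl acetate with LiN(iPr)2 and Me3SiCl, should add to 10 in toluene at 80 to 110 °C with the same orientation (CH2 to pyrone C6). Decarboxylation and 1,2-elimination of silanol then aromatise the ring to methyl 2-(methoxymethoxy)-6-{2-[4-(methoxymethoxy)phenyl]ethyl}-3-(3-methylbut-2-enyl)-4-(trimethylsilyloxy)benzoate F2. F2 loses its silyl group on work-up with aqueous citric acid and rejoins the route at phenol 17.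

**Step 6.** Two processes threaten it. Disproportionation of monolithium acetylide 12 while the mixture is warmed for oxygen transfer would remove it from solution. Ynolate 13, less hindered at carbon than substituted ynolates, may be silylated at carbon instead of oxygen.
Fallback: block the carbon terminus. Acetylide 12 is silylated with Me3SiCl to ethynyltrimethylsilane F3 (also commercially available). F3 is lithiated, oxygenated with t-BuOOLi and silylated with iPr3SiOTf to give 1-(triisopropylsilyloxy)-2-(trimethylsilyl)ethyne F4, in which the bulky silyl electrophile should go to oxygen because the carbon terminus is already silylated. K2CO3 in MeOH at 0 °C should then cleave the C–SiMe3 bond selectively and return to 14.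

**Step 9.** C-alkylation at C5 may be slow, since the ester para to O4 lowers the nucleophilicity of the phenol and C5 lies next to the arylethyl chain. Self-condensation of 18, or addition of O4–H to the neighbouring prenyl double bond, may then overtake the annulation.
Fallback: build the pyran by O-alkylation and sigmatropic rearrangement instead of condensation. Phenol 17 is alkylated with 3-chloro-3-methylbut-1-yne (K2CO3, KI, CuI cat., acetone) to methyl 2-(methoxymethoxy)-6-{2-[4-(methoxymethoxy)phenyl]ethyl}-4-[(2-methylbut-3-yn-2-yl)oxy]-3-(3-methylbut-2-enyl)benzoate F5. Heating in N,N-diethylaniline at about 160 °C should cause propargyl Claisen rearrangement to C5 (the only free ortho carbon), 1,5-hydrogen shift and 6π closure, giving chromene 20.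

**Step 4.** The allyl transfer may lose site selectivity: attack at the substituted terminus of the allyl ligand (reverse prenyl), persistence of the O-allyl isomer, or a second allylation at C3.
Fallback: install the prenyl group before the ring exists. Keto diester 4 is monoalkylated with 1-bromo-3-methylbut-2-ene (K2CO3, acetone) to dimethyl 2-(3-methylbut-2-enyl)-3-oxopentanedioate F6. C-acylation of its remaining methylene with acid chloride 5 (MgCl2, pyridine) gives dimethyl 2-(3-methylbut-2-enyl)-4-{3-[4-(methoxymethoxy)phenyl]propanoyl}-3-oxopentanedioate F7. DBU-mediated lactonisation onto the ester beside the prenyl-bearing carbon returns to 9.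

## Further compounds

F1 | step 7 | 1,1-bis(trimethylsilyloxy)ethene | C=C(O[Si](C)(C)C)O[Si](C)(C)C
F2 | step 7 | methyl 2-(methoxymethoxy)-6-{2-[4-(methoxymethoxy)phenyl]ethyl}-3-(3-methylbut-2-enyl)-4-(trimethylsilyloxy)benzoate | COC(=O)c1c(OCOC)c(CC=C(C)C)c(O[Si](C)(C)C)cc1CCc1ccc(OCOC)cc1
F3 | step 6 | ethynyltrimethylsilane | C#C[Si](C)(C)C
F4 | step 6 | 1-(triisopropylsilyloxy)-2-(trimethylsilyl)ethyne | C[Si](C)(C)C#CO[Si](C(C)C)(C(C)C)C(C)C
F5 | step 9 | methyl 2-(methoxymethoxy)-6-{2-[4-(methoxymethoxy)phenyl]ethyl}-4-[(2-methylbut-3-yn-2-yl)oxy]-3-(3-methylbut-2-enyl)benzoate | COC(=O)c1c(OCOC)c(CC=C(C)C)c(OC(C)(C)C#C)cc1CCc1ccc(OCOC)cc1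
F6 | step 4 | dimethyl 2-(3-methylbut-2-enyl)-3-oxopentanedioate | COC(=O)CC(=O)C(CC=C(C)C)C(=O)OC
F7 | step 4 | dimethyl 2-(3-methylbut-2-enyl)-4-{3-[4-(methoxymethoxy)phenyl]propanoyl}-3-oxopentanedioate | COC(=O)C(CC=C(C)C)C(=O)C(C(=O)OC)C(=O)CCc1ccc(OCOC)cc1
A1 | alternative 1 | 5-bromo-7-(methoxymethoxy)-2,2-dimethyl-2H-chromene | COCOc1cc(Br)c2C=CC(C)(C)Oc2c1
A2 | alternative 1 | 2-bromo-4-(methoxymethoxy)-6-(trimethylsilyl)phenyl trifluoromethanesulfonate | COCOc1cc(Br)c(OS(=O)(=O)C(F)(F)F)c([Si](C)(C)C)c1
A3 | alternative 2 | methyl 5-{2-[4-(tert-butyldimethylsilyloxy)phenyl]ethyl}-7-hydroxy-2,2-dimethyl-8-(3-methylbut-2-enyl)-3-oxochromane-6-carboxylate | COC(=O)c1c(O)c(CC=C(C)C)c2OC(C)(C)C(=O)Cc2c1CCc1ccc(O[Si](C)(C)C(C)(C)C)cc1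
A4 | alternative 2 | methyl 4-{2-[4-(tert-butyldimethylsilyloxy)phenyl]ethyl}-6-hydroxy-2,2-dimethyl-7-(3-methylbut-2-enyl)-3-oxo-2,3-dihydro-1-benzofuran-5-carboxylate | COC(=O)c1c(O)c(CC=C(C)C)c2OC(C)(C)C(=O)c2c1CCc1ccc(O[Si](C)(C)C(C)(C)C)cc1
A5 | alternative 3 | methyl trans-2-hydroxy-6-{2-[4-(methoxymethoxy)phenyl]ethyl}-3-(3-methylbut-2-enyl)-4-oxocyclohex-2-ene-1-carboxylate (racemic, one enantiomer drawn) | COC(=O)[C@H]1[C@H](CCc2ccc(OCOC)cc2)CC(=O)C(CC=C(C)C)=C1O
A6 | alternative 3 | (E)-1-[4-(methoxymethoxy)phenyl]-9-methyldeca-3,8-dien-5-one | COCOc1ccc(CC/C=C/C(=O)CCC=C(C)C)cc1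
A7 | alternative 3 | methyl 2,4-dihydroxy-6-{2-[4-(methoxymethoxy)phenyl]ethyl}-3-(3-methylbut-2-enyl)benzoate | COC(=O)c1c(O)c(CC=C(C)C)c(O)cc1CCc1ccc(OCOC)cc1
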